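A direct plan would build the carbocycle first and close the pyran last: a catalytic aldol would give the keto diester A1, a Dieckmann closure the cyclohexane-1,3-dione A2, enol triflation and Sonogashira coupling the ynenone A3, and a formylation at C8a (A4) would feed an AuCl3-catalysed closure of the pyran ring.
Its weakest steps would be:
(a) the monotriflation of the unsymmetrical 1,3-dione A2, where two enol oxygens compete and only a steric bias decides which is sulfonylated;
(b) the formylation of A3 at C8a to A4, a γ- against α-selective C–C bond formation next to the epimerisable C8 on an electrophile-sensitive enyne, needed only because the pyran is closed late;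
(c) the run-up to A3, about twelve steps in a line, in which thioester exchange, silyl protection and ozonolysis build nothing of the core, and in which the Dieckmann step puts a β-silyloxy ester under strong base.

**Retrosynthetic overview**
The pyran ring of the target (O2, C1, C3, C4, C4a, C8a, with the exocyclic C4a=C5 bond and the first side-chain carbon on C3) is kojic acid in disguise: its ring carbonyl carbon is C4a, its enolic C–OH carbon is C8a, and its CH2OH group becomes the acrylate; the pyran is bought, not made.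
The carbocycle is annulated onto it: C8–C8a by cross-coupling of the kojic triflate with a zinc enolate that carries the chiral ester; C7–C8 with both stereocentres by a catalytic Mukaiyama aldol to butane-2,3-dione, which supplies C5, C6, C7 and the C7 methyl group.
The key step closes the carbocycle by joining the C5 enol carbon to the activated pyranone carbon C4a, which creates the C4a=C5 bond and the 4-pyranylidene ketone in one operation.
Ring order is pyran (bought), then carbocycle; by design there is no 1,3-dione to triflate, no formylation, no late pyran closure and no strong base on a β-silyloxy ester, and the route has nine steps.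

Key step: step 8

Remark: locants C1 to C8a and O2 are those of the isochromene core of the target and are used for the corresponding atoms of all intermediates; the (R,R) ligand in step 7 is assigned by analogy with additions to pyruvate esters, and the (S,S) ligand would be used if the sense of induction proved opposite.

Step 1
Reactants: 1 kojic acid
Product: 2 6-(hydroxymethyl)-4-oxo-4H-pyran-3-yl trifluoromethanesulfonate
Conditions: PhNTf2 (1.05 equiv), Et3N, DMF, 0 °C to rt
Reagents that add atoms: N-phenylbis(trifluoromethanesulfonimide), O=S(=O)(N(c1ccccc1)S(=O)(=O)C(F)(F)F)C(F)(F)F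
Why: Selective O-sulfonylation of a vinylogous acid: the enolic 5-OH (pKa about 8) is deprotonated by the amine and triflated by the mild imide reagent, which leaves the primary alcohol alone.

Step 2
Reactants: 2 6-(hydroxymethyl)-4-oxo-4H-pyran-3-yl trifluoromethanesulfonate; 3 tert-butyl (triphenylphosphoranylidene)acetate
Product: 5 tert-butyl (E)-3-{4-oxo-5-[(trifluoromethanesulfonyl)oxy]-4H-pyran-2-yl}prop-2-enoate, via pyranone aldehyde 4 (not isolated)
Conditions: MnO2 (activated, excess), 3 (1.3 equiv), CH2Cl2, reflux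
Reagents that add atoms: none
Why: Tandem oxidation–Wittig olefination: MnO2 oxidises the allylic-type hydroxymethyl group and the stabilised ylide traps the electrophilic aldehyde 4 as it forms, E-selectively.

Step 3
Reactants: 6 (S)-1-bromo-2-methylbutane; 7 N-methoxy-N-methylacetamide
Product: 9 (S)-4-methylhexan-2-one, via Grignard reagent 8 (not isolated)
Conditions: Mg, THF, reflux; then 7, THF, 0 °C; aq. NH4Cl
Reagents that add atoms: none
Why: Weinreb ketone synthesis: the chelated tetrahedral adduct prevents a second addition, and the stereocentre β to magnesium is not touched.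

Step 4
Reactants: 9 (S)-4-methylhexan-2-one
Product: 10 (2S,4S)-4-methylhexan-2-ol
Conditions: ADH-A (Rhodococcus ruber), NADH (cat.), i-PrOH, phosphate buffer pH 7.5, 30 °C
Reagents that add atoms: none
Why: Ketoreductase reduction with isopropanol as hydride source: the (S)-selective enzyme should deliver hydride to the re face of the methyl ketone and set C2 as S under enzyme control, independent of the remote C4 centre.

Step 5
Reactants: 10 (2S,4S)-4-methylhexan-2-ol; 11 bromoacetyl bromide
Product: 12 (2S,4S)-4-methylhexan-2-yl bromoacetate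
Conditions: pyridine, CH2Cl2, 0 °C
Reagents that add atoms: none
Why: O-Acylation of the secondary alcohol by an acid bromide, with retention because the C–O bond of the alcohol is not broken.

Step 6
Reactants: 5 tert-butyl (E)-3-{4-oxo-5-[(trifluoromethanesulfonyl)oxy]-4H-pyran-2-yl}prop-2-enoate; 12 (2S,4S)-4-methylhexan-2-yl bromoacetate
Product: 14 (2S,4S)-4-methylhexan-2-yl 2-{6-[(1E)-3-tert-butoxy-3-oxoprop-1-en-1-yl]-4-oxo-4H-pyran-3-yl}acetate, via zinc enolate 13 (not isolated)
Conditions: 12, Zn (activated with Me3SiCl), THF, rt; then 5, Pd2(dba)3 (2.5 mol%), XPhos (10 mol%), THF, 45 °C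
Reagents that add atoms: none
Why: Reformatsky reagent formation and Negishi-type cross-coupling (α-arylation of a zinc ester enolate): the electron-poor enol triflate adds readily to zerovalent palladium, the mild zinc enolate tolerates the acrylate and the pyranone, and the C8–C8a bond is formed.

Step 7
Reactants: 14 (2S,4S)-4-methylhexan-2-yl 2-{6-[(1E)-3-tert-butoxy-3-oxoprop-1-en-1-yl]-4-oxo-4H-pyran-3-yl}acetate; 15 butane-2,3-dione
Product: 17 (2S,4S)-4-methylhexan-2-yl (2R,3R)-2-{6-[(1E)-3-tert-butoxy-3-oxoprop-1-en-1-yl]-4-oxo-4H-pyran-3-yl}-3-methyl-4-oxo-3-[(trimethylsilyl)oxy]pentanoate, via ketene silyl acetal 16 (not isolated)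
Conditions: LiN(SiMe3)2, Me3SiCl, THF, −78 °C; pentane, filtration; then 15, Cu(OTf)2 (10 mol%), (R,R)-t-Bu-box [2,2'-(propane-2,2-diyl)bis((4R)-4-tert-butyl-4,5-dihydrooxazole)] (11 mol%), CH2Cl2, −78 °C; non-acidic work-up
Reagents that add atoms: chlorotrimethylsilane, C[Si](C)(C)Cl
Why: Catalytic enantioselective Mukaiyama aldol addition to a chelating 1,2-diketone: the square-planar divalent copper chelate of the dione exposes one carbonyl face, so the (R,R) ligand should set C7 as R, the open transition state should give the syn adduct (C8 R) from either ketene acetal geometry, and silyl transfer leaves the C7 trimethylsilyl ether.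

Step 8
Reactants: 17 (2S,4S)-4-methylhexan-2-yl (2R,3R)-2-{6-[(1E)-3-tert-butoxy-3-oxoprop-1-en-1-yl]-4-oxo-4H-pyran-3-yl}-3-methyl-4-oxo-3-[(trimethylsilyl)oxy]pentanoate
Product: 20 tert-butyl (E)-3-[(7R,8R)-7-methyl-8-{[(2S,4S)-4-methylhexan-2-yl]oxycarbonyl}-6-oxo-7-[(trimethylsilyl)oxy]-7,8-dihydro-6H-isochromen-3-yl]prop-2-enoate, via enol silane 18 (not isolated), via triflyloxypyrylium triflate 19 (not isolated)
Conditions: LiN(i-Pr)2, Me3SiCl (in situ quench), THF, −78 °C; pentane, filtration; then Tf2O (1.0 equiv), 2,6-di-tert-butyl-4-methylpyridine, CH2Cl2, −78 to −20 °C; aq. NaHCO3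
Reagents that add atoms: none
Why: Proposed new method: kinetic deprotonation of the only enolisable ketone position (the C5 methyl group) and O-silylation give enol silane 18; Tf2O then sulfonylates the amide-like pyranone oxygen to the 4-(triflyloxy)pyrylium ion 19, whose γ-carbon C4a is attacked by the tethered enol silane, and loss of triflate, Me3SiOTf and the C5 proton (to the hindered pyridine) leaves the neutral 4-pyranylidene ketone. The closest known reactions are the Knoevenagel-type condensation of 4-pyranones with CH-acids in acetic anhydride (through 4-acyloxypyrylium ions), the displacement of 4-alkoxy, 4-chloro and 4-alkylsulfanyl groups of pyrylium salts by carbon nucleophiles, and the capture of Tf2O-activated amides by enol silanes. The carbocycle (C4a–C5–C6–C7–C8–C8a) closes by a 6-(enolendo)-exo-trig attack that forms the C4a–C5 bond, which ends as the C4a=C5 double bond. No stereocentre is formed: C7 is quaternary and C8 sits on a β-position of the pyrylium ring, where a C–H bond is not acidified, so both centres from step 7 should be carried through under these buffered, base-free conditions. The step needs attack at C4a and not at C1, which would also close a six-membered ring; this should be secured because a sulfonyloxy group, unlike a silyloxy group, does not donate into C4a, so the soft enol silane should follow the large γ-coefficient of the pyrylium LUMO (as enol silanes do with N-acylpyridinium ions), and only the C4a adduct can lose triflate irreversibly.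

Step 9
Reactants: 20 tert-butyl (E)-3-[(7R,8R)-7-methyl-8-{[(2S,4S)-4-methylhexan-2-yl]oxycarbonyl}-6-oxo-7-[(trimethylsilyl)oxy]-7,8-dihydro-6H-isochromen-3-yl]prop-2-enoate
Product: 21 (E)-3-[(7R,8R)-7-hydroxy-7-methyl-8-{[(2S,4S)-4-methylhexan-2-yl]oxycarbonyl}-6-oxo-7,8-dihydro-6H-isochromen-3-yl]prop-2-enoic acid
Conditions: CF3CO2H/CH2Cl2/H2O (10:10:1), 0 °C to rt
Reagents that add atoms: none
Why: Acidolysis: the tert-butyl ester fragments by an E1 pathway and the tertiary trimethylsilyl ether is hydrolysed, while the secondary ester, the α-ketol and the reversibly protonated pyranylidene ketone should survive.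

**Compound list**
1 | kojic acid [5-hydroxy-2-(hydroxymethyl)-4H-pyran-4-one] | OCC1=CC(=O)C(O)=CO1 | starting material
2 | 6-(hydroxymethyl)-4-oxo-4H-pyran-3-yl trifluoromethanesulfonate | OCC1=CC(=O)C(OS(=O)(=O)C(F)(F)F)=CO1 | intermediate
3 | tert-butyl (triphenylphosphoranylidene)acetate | CC(C)(C)OC(=O)C=P(c1ccccc1)(c1ccccc1)c1ccccc1 | starting material
4 | 6-formyl-4-oxo-4H-pyran-3-yl trifluoromethanesulfonate | O=CC1=CC(=O)C(OS(=O)(=O)C(F)(F)F)=CO1 | intermediate (not isolated)
5 | tert-butyl (E)-3-{4-oxo-5-[(trifluoromethanesulfonyl)oxy]-4H-pyran-2-yl}prop-2-enoate | CC(C)(C)OC(=O)/C=C/C1=CC(=O)C(OS(=O)(=O)C(F)(F)F)=CO1 | intermediate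
6 | (S)-1-bromo-2-methylbutane | CC[C@H](C)CBr | starting material
7 | N-methoxy-N-methylacetamide | CC(=O)N(C)OC | starting material
8 | (S)-2-methylbutylmagnesium bromide | CC[C@H](C)C[Mg]Br | intermediate (not isolated)
9 | (S)-4-methylhexan-2-one | CC[C@H](C)CC(C)=O | intermediate
10 | (2S,4S)-4-methylhexan-2-ol | CC[C@H](C)C[C@H](C)O | intermediate
11 | bromoacetyl bromide | BrCC(Br)=O | starting material
12 | (2S,4S)-4-methylhexan-2-yl bromoacetate | CC[C@H](C)C[C@H](C)OC(=O)CBr | intermediate
13 | [2-{[(2S,4S)-4-methylhexan-2-yl]oxy}-2-oxoethyl]zinc bromide (Reformatsky reagent of 12) | CC[C@H](C)C[C@H](C)OC(=O)C[Zn]Br | intermediate (not isolated)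
14 | (2S,4S)-4-methylhexan-2-yl 2-{6-[(1E)-3-tert-butoxy-3-oxoprop-1-en-1-yl]-4-oxo-4H-pyran-3-yl}acetate | CC[C@H](C)C[C@H](C)OC(=O)CC1=COC(/C=C/C(=O)OC(C)(C)C)=CC1=O | intermediate
15 | butane-2,3-dione | CC(=O)C(C)=O | starting material
16 | tert-butyl (E)-3-{5-[2-{[(2S,4S)-4-methylhexan-2-yl]oxy}-2-[(trimethylsilyl)oxy]ethenyl]-4-oxo-4H-pyran-2-yl}prop-2-enoate (ketene silyl acetal of 14, mixture of geometries) | CC[C@H](C)C[C@H](C)OC(O[Si](C)(C)C)=CC1=COC(/C=C/C(=O)OC(C)(C)C)=CC1=O | intermediate (not isolated)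
17 | (2S,4S)-4-methylhexan-2-yl (2R,3R)-2-{6-[(1E)-3-tert-butoxy-3-oxoprop-1-en-1-yl]-4-oxo-4H-pyran-3-yl}-3-methyl-4-oxo-3-[(trimethylsilyl)oxy]pentanoate (precursor of the key step; C7 and C8 set) | CC[C@H](C)C[C@H](C)OC(=O)[C@@H]([C@@](C)(O[Si](C)(C)C)C(C)=O)C1=COC(/C=C/C(=O)OC(C)(C)C)=CC1=O | intermediate
18 | (2S,4S)-4-methylhexan-2-yl (2R,3R)-2-{6-[(1E)-3-tert-butoxy-3-oxoprop-1-en-1-yl]-4-oxo-4H-pyran-3-yl}-3-methyl-3,4-bis[(trimethylsilyl)oxy]pent-4-enoate (C5=C6 enol silane) | CC[C@H](C)C[C@H](C)OC(=O)[C@@H]([C@@](C)(O[Si](C)(C)C)C(=C)O[Si](C)(C)C)C1=COC(/C=C/C(=O)OC(C)(C)C)=CC1=O | intermediate (not isolated)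
19 | 2-[(E)-3-tert-butoxy-3-oxoprop-1-en-1-yl]-5-[(2R,3R)-1-{[(2S,4S)-4-methylhexan-2-yl]oxy}-3-methyl-1-oxo-3,4-bis[(trimethylsilyl)oxy]pent-4-en-2-yl]-4-[(trifluoromethanesulfonyl)oxy]pyrylium trifluoromethanesulfonate | CC[C@H](C)C[C@H](C)OC(=O)[C@@H]([C@@](C)(O[Si](C)(C)C)C(=C)O[Si](C)(C)C)c1c[o+]c(/C=C/C(=O)OC(C)(C)C)cc1OS(=O)(=O)C(F)(F)F.[O-]S(=O)(=O)C(F)(F)F | intermediate (not isolated)
20 | tert-butyl (E)-3-[(7R,8R)-7-methyl-8-{[(2S,4S)-4-methylhexan-2-yl]oxycarbonyl}-6-oxo-7-[(trimethylsilyl)oxy]-7,8-dihydro-6H-isochromen-3-yl]prop-2-enoate | CC[C@H](C)C[C@H](C)OC(=O)[C@@H]1C2=COC(/C=C/C(=O)OC(C)(C)C)=CC2=CC(=O)[C@]1(C)O[Si](C)(C)C | intermediate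
21 | (E)-3-[(7R,8R)-7-hydroxy-7-methyl-8-{[(2S,4S)-4-methylhexan-2-yl]oxycarbonyl}-6-oxo-7,8-dihydro-6H-isochromen-3-yl]prop-2-enoic acid | CC[C@H](C)C[C@H](C)OC(=O)[C@@H]1C2=COC(/C=C/C(=O)O)=CC2=CC(=O)[C@]1(C)O | target

**Step count and risk**
Total steps: 9. Longest linear sequence: 7 (steps 3, 4, 5, 6, 7, 8, 9).

Steps most likely to fail:

1. Step 8 (bears the label). What may go wrong: attack of the enol silane at C1 instead of C4a (an α-addition to the pyrylium ion that closes the isomeric six-membered ring), or sulfonylation of the enol silane by Tf2O before the pyranone is activated. Fallback with known chemistry, in which a sulfur tether can deliver C5 only to C4a: it sets out from 18. N-Bromosuccinimide (THF, −78 °C) would give the bromomethyl ketone F1. Lawesson's reagent (toluene, 60 °C) would thionate the vinylogous-ester carbonyl, well before the hindered ketone or the esters, to the pyran-4-thione F2, which should S-alkylate itself with the bromomethyl ketone to the bridged 4-(alkylsulfanyl)pyrylium bromide F3. PPh3 and Et3N (CH2Cl2, rt; Eschenmoser sulfide contraction by thiirane formation and sulfur extrusion) would then form the C4a=C5 bond, and the sequence comes back to the route at 20.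

2. Step 7. What may go wrong: loss of turnover or of facial control because the Lewis-basic pyranone competes with the dione for copper, erosion of the syn preference with the bulky pyranonyl-substituted ketene acetal, or epimerisation at C8 during handling. Fallback that replaces catalyst control by separation: it sets out from 14. Soft enolisation (TiCl4, i-Pr2NEt, CH2Cl2, −78 °C) and addition of 15 would give the aldol without catalyst control; since the resident (2S,4S)-ester makes all four C7/C8 isomers diastereomers, the (2R,3R)-alcohol F4 would be separated by chromatography and silylated with N-(trimethylsilyl)imidazole (CH2Cl2, rt), which comes back to the route at 17.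

3. Step 6. What may go wrong: slow oxidative addition or transmetallation, so that the zinc enolate adds in conjugate fashion to the pyranone or the acrylate, or cleavage of the S–O bond of the triflate. Fallback that brings in C8 as an allyl group and makes the ester by acylation: it sets out from 5. Stille coupling (allyltributylstannane, Pd(PPh3)4, LiCl, 1,4-dioxane, 90 °C) would give the allylpyranone F5; Lemieux–Johnson cleavage (OsO4 cat., NaIO4, 2,6-lutidine, dioxane/H2O) the aldehyde F6; Pinnick oxidation (NaClO2, NaH2PO4, 2-methylbut-2-ene, t-BuOH/H2O) the acid F7; and Steglich esterification with alcohol 10 (DCC, DMAP cat., CH2Cl2) comes back to the route at 14.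

Further compounds
F1 | step 8 | (2S,4S)-4-methylhexan-2-yl (2R,3R)-5-bromo-2-{6-[(1E)-3-tert-butoxy-3-oxoprop-1-en-1-yl]-4-oxo-4H-pyran-3-yl}-3-methyl-4-oxo-3-[(trimethylsilyl)oxy]pentanoate | CC[C@H](C)C[C@H](C)OC(=O)[C@@H]([C@@](C)(O[Si](C)(C)C)C(=O)CBr)C1=COC(/C=C/C(=O)OC(C)(C)C)=CC1=O
F2 | step 8 | (2S,4S)-4-methylhexan-2-yl (2R,3R)-5-bromo-2-{6-[(1E)-3-tert-butoxy-3-oxoprop-1-en-1-yl]-4-thioxo-4H-pyran-3-yl}-3-methyl-4-oxo-3-[(trimethylsilyl)oxy]pentanoate | CC[C@H](C)C[C@H](C)OC(=O)[C@@H]([C@@](C)(O[Si](C)(C)C)C(=O)CBr)C1=COC(/C=C/C(=O)OC(C)(C)C)=CC1=S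
F3 | step 8 | bridged 4-(alkylsulfanyl)pyrylium bromide in which sulfur links C4a and C5 (seven-membered thia ring fused to the pyrylium ring; C6 ketone, C7 methyl and trimethylsilyloxy, C8 (2S,4S)-4-methylhexan-2-yl ester, C3 tert-butyl (E)-acrylate; 7R,8R) | CC[C@H](C)C[C@H](C)OC(=O)[C@@H]1c2c[o+]c(/C=C/C(=O)OC(C)(C)C)cc2SCC(=O)[C@]1(C)O[Si](C)(C)C.[Br-]
F4 | step 7 | (2S,4S)-4-methylhexan-2-yl (2R,3R)-2-{6-[(1E)-3-tert-butoxy-3-oxoprop-1-en-1-yl]-4-oxo-4H-pyran-3-yl}-3-hydroxy-3-methyl-4-oxopentanoate | CC[C@H](C)C[C@H](C)OC(=O)[C@@H]([C@@](C)(O)C(C)=O)C1=COC(/C=C/C(=O)OC(C)(C)C)=CC1=O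
F5 | step 6 | tert-butyl (E)-3-[4-oxo-5-(prop-2-en-1-yl)-4H-pyran-2-yl]prop-2-enoate | CC(C)(C)OC(=O)/C=C/C1=CC(=O)C(CC=C)=CO1
F6 | step 6 | tert-butyl (E)-3-[4-oxo-5-(2-oxoethyl)-4H-pyran-2-yl]prop-2-enoate | CC(C)(C)OC(=O)/C=C/C1=CC(=O)C(CC=O)=CO1
F7 | step 6 | 2-{6-[(1E)-3-tert-butoxy-3-oxoprop-1-en-1-yl]-4-oxo-4H-pyran-3-yl}acetic acid | CC(C)(C)OC(=O)/C=C/C1=CC(=O)C(CC(=O)O)=CO1
A1 | direct plan | 1-methyl 4-[(2S,4S)-4-methylhexan-2-yl] (2R,3R)-2-methyl-3-(2-oxopropyl)-2-[(triethylsilyl)oxy]butanedioate | CC[C@H](C)C[C@H](C)OC(=O)[C@H](CC(C)=O)[C@@](C)(O[Si](CC)(CC)CC)C(=O)OC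
A2 | direct plan | (2S,4S)-4-methylhexan-2-yl (1R,2R)-2-methyl-3,5-dioxo-2-[(triethylsilyl)oxy]cyclohexane-1-carboxylate | CC[C@H](C)C[C@H](C)OC(=O)[C@@H]1CC(=O)CC(=O)[C@]1(C)O[Si](CC)(CC)CC
A3 | direct plan | (2S,4S)-4-methylhexan-2-yl (1R,6R)-3-[(E)-5-tert-butoxy-5-oxopent-3-en-1-yn-1-yl]-6-methyl-5-oxo-6-[(triethylsilyl)oxy]cyclohex-3-ene-1-carboxylate | CC[C@H](C)C[C@H](C)OC(=O)[C@@H]1CC(C#C/C=C/C(=O)OC(C)(C)C)=CC(=O)[C@]1(C)O[Si](CC)(CC)CC
A4 | direct plan | (2S,4S)-4-methylhexan-2-yl (1R,6R)-3-[(E)-5-tert-butoxy-5-oxopent-3-en-1-yn-1-yl]-2-(dimethoxymethyl)-6-methyl-5-oxo-6-[(triethylsilyl)oxy]cyclohex-3-ene-1-carboxylate (epimers at C8a) | CC[C@H](C)C[C@H](C)OC(=O)[C@@H]1C(C(OC)OC)C(C#C/C=C/C(=O)OC(C)(C)C)=CC(=O)[C@]1(C)O[Si](CC)(CC)CC
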